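The plan cuts the C1–C10 bond of ring A (drimane numbering). C10 is the methyl-bearing ring-fusion carbon next to the exocyclic C9=C11 styrene, so ionising a C10 alcohol gives a cation delocalised over C10, C9 and C11 and held by the electron-rich arene; an allylsilane on the C4 side chain of C5 then attacks C10 through C1. This single operation closes ring A, creates the quaternary stereocentre C10 cis to the C5–C4 bond and restores the E C9=C11 alkene. The precursor is a pulegone-derived ring B cyclohexanol carrying the arylmethylidene at C9 and a 1-silylallyl group on the gem-dimethyl carbon C4; phenols are MOM ethers, the aryl aldehyde a dioxolane.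

Key step: step 7

Remark: drimane numbering is used (ring B = C5–C10; ring A = C1–C5 and C10; C11 = benzylic carbon); compounds 8–16 are carried as epimer mixtures at the silyl-bearing carbon C3, and 15 also at the carbinol carbon C10, because both centres are destroyed in step 7.
Remark: MOM ethers are chosen for the three phenols because removing three aryl methyl ethers would need a strong Lewis acid or hot thiolate, whereas MOM ethers fall off with the dioxolane in dilute acid that the ortho-hydroxylated C9=C11 styrene should tolerate.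
Remark: the condensation in step 5 is run under kinetic control because allylic strain in the arylidene ketone pushes the C8 methyl axial, which could make the wrong C5 epimer the thermodynamic one.

Step 1
Reactants: 1 2,4,5-trihydroxybenzaldehyde
Product: 2 2,4,5-tris(methoxymethoxy)benzaldehyde
Conditions: MOMCl, i-Pr2NEt, CH2Cl2, 0 °C → rt
Reagents that add atoms: chloromethyl methyl ether (MOMCl), COCCl
Why: Williamson-type O-alkylation of the three phenols by the highly reactive α-chloro ether under amine base gives the tris-MOM ether, which later directs the lithiation and is removable with dilute acid.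

Step 2
Reactants: 2 2,4,5-tris(methoxymethoxy)benzaldehyde
Product: 3 2-[2,4,5-tris(methoxymethoxy)phenyl]-1,3-dioxolane
Conditions: TMSOCH2CH2OTMS, TMSOTf (cat.), CH2Cl2, −78 → −20 °C; pyridine
Reagents that add atoms: 1,2-bis(trimethylsilyloxy)ethane, C[Si](C)(C)OCCO[Si](C)(C)C
Why: Noyori acetalisation transfers the glycol unit from its bis-silyl ether under catalytic TMSOTf in an aprotic medium at low temperature, so the aldehyde becomes a dioxolane without acid-catalysed exchange of the MOM ethers.

Step 3
Reactants: 3 2-[2,4,5-tris(methoxymethoxy)phenyl]-1,3-dioxolane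
Product: 5 3-(1,3-dioxolan-2-yl)-2,5,6-tris(methoxymethoxy)benzaldehyde, via aryllithium 4 (not isolated)
Conditions: n-BuLi, THF, 0 °C; DMF, −78 °C → rt; aq NH4Cl
Reagents that add atoms: N,N-dimethylformamide, CN(C)C=O
Why: Directed ortho-metalation by n-BuLi should occur at the only C–H flanked by two OMOM groups (stronger directors than the dioxolane that flanks the other free position), and the aryllithium is formylated by DMF.

Step 4
Reactants: 6 (S)-pulegone; 7 (E)-1,3-bis(trimethylsilyl)propene
Product: 10 (2R,5S)-5-methyl-2-[2-methyl-3-(trimethylsilyl)pent-4-en-2-yl]cyclohexan-1-one (trans ketone; C3 epimers), via trichlorotitanium enolate 8 (not isolated), via C5-epimeric ketone mixture 9 (not isolated)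
Conditions: TiCl4, CH2Cl2, −78 → −40 °C; aq NaHCO3; NaOMe (cat.), MeOH, rt
Reagents that add atoms: none
Why: Hosomi–Sakurai conjugate allylation: the TiCl4-activated enone is attacked at its β-carbon C4 by the allylsilane carbon remote from the allylic silicon, so the second silyl group stays on C3 as a new allylsilane, and base equilibration of the α-centre C5 should place the bulky side chain equatorial and trans to the C8 methyl as in menthone, while C3 forms without control and is carried as an epimer mixture.

Step 5
Reactants: 10 (2R,5S)-5-methyl-2-[2-methyl-3-(trimethylsilyl)pent-4-en-2-yl]cyclohexan-1-one; 5 3-(1,3-dioxolan-2-yl)-2,5,6-tris(methoxymethoxy)benzaldehyde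
Product: 14 (2E,3S,6R)-2-{[3-(1,3-dioxolan-2-yl)-2,5,6-tris(methoxymethoxy)phenyl]methylidene}-3-methyl-6-[2-methyl-3-(trimethylsilyl)pent-4-en-2-yl]cyclohexan-1-one, via lithium enolate 11 (not isolated), via lithium aldolate 12 (not isolated), via aldol mesylate 13 (not isolated)
Conditions: LiN(i-Pr)2, THF, −78 °C; 5; MsCl, −78 → 0 °C; DBU, 0 °C → rt
Reagents that add atoms: none
Why: Directed aldol condensation: LiN(i-Pr)2 removes a proton from the less hindered C9 methylene, the enolate adds to aldehyde 5, and mesylation then E1cB elimination with DBU gives the E arylidene ketone (aryl anti to the carbonyl) under kinetic conditions that should leave the C5–H untouched.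

Step 6
Reactants: 14 the E arylidene ketone
Product: 15 (2E,3S,6R)-2-{[3-(1,3-dioxolan-2-yl)-2,5,6-tris(methoxymethoxy)phenyl]methylidene}-1,3-dimethyl-6-[2-methyl-3-(trimethylsilyl)pent-4-en-2-yl]cyclohexan-1-ol (tertiary C10 alcohol; key-step precursor)
Conditions: MeLi, CeCl3, THF, −78 °C; aq NaHCO3 (crude 15 taken on)
Reagents that add atoms: methyllithium, [Li]C
Why: Organocerium 1,2-addition: the weakly basic and oxophilic MeCeCl2 adds to the hindered, enolisable C10 carbonyl without conjugate addition or enolisation, and the configuration of the new carbinol centre is immaterial because it is ionised in step 7.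

Step 7
Reactants: 15 the tertiary C10 alcohol
Product: 17 2-{3-[(E)-((2S,4aR,8aS)-2,5,5,8a-tetramethyl-3,4,4a,5,8,8a-hexahydronaphthalen-1(2H)-ylidene)methyl]-2,4,5-tris(methoxymethoxy)phenyl}-1,3-dioxolane (cis-fused; C2=C3 alkene in ring A), via allyl cation 16 (not isolated)
Conditions: Sc(OTf)3 (5 mol %), 4 Å MS, CH2Cl2, −40 → 0 °C; Et3N
Reagents that add atoms: none
Why: Sc(OTf)3 ionises the tertiary C10 alcohol to the C10–C9–C11 allyl cation 16, stabilised from C11 by the 2,6-dioxygenated arene; the γ-carbon C1 of the allylsilane adds to C10 and the β-silyl cation at C2 loses the silyl group from C3 (anti SE2′), leaving C2=C3 and returning the catalyst. The closest known reaction type is the allylsilane-terminated cation–olefin cyclisation, an intramolecular Hosomi–Sakurai allylation of an ionised allylic alcohol. Ring A closes 6-endo-trig with respect to the C1=C2 alkene and exo with respect to the allyl cation, while attack at C11 would need an eight-membered ring. The new quaternary stereocentre C10 is controlled by C5: when the side chain is pseudoaxial (favoured by allylic strain with the C10 methyl) the tether reaches only the face carrying the C5–C4 bond, when it is pseudoequatorial the chair-like axial attack uses the same face, and this face is also opposite the pseudoaxial C8 methyl, so C1 ends cis to C4 and the C10 methyl cis to H5. The step needs C10 over C11 attack (ring size), E geometry at C9=C11 (the aryl group avoids the C10 methyl in cation and product) and ring closure faster than proton loss or protodesilylation, which the gem-dimethyl group at C4, the low temperature, the catalytic acid loading and the molecular sieves are meant to secure. Both C3 epimers and both carbinol epimers converge on 17.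

Step 8
Reactants: 17 the cyclised diene
Product: 18 2-{3-[(E)-((2S,4aR,8aS)-2,5,5,8a-tetramethyloctahydronaphthalen-1(2H)-ylidene)methyl]-2,4,5-tris(methoxymethoxy)phenyl}-1,3-dioxolane
Conditions: 2-nitrobenzenesulfonylhydrazide, Et3N, CH2Cl2, rt
Reagents that add atoms: none
Why: Diimide reduction (concerted syn transfer of two hydrogens) is very sensitive to substitution and shielding, so the cis-disubstituted C2=C3 alkene of ring A should be saturated while the trisubstituted C9=C11 styrene, flanked by quaternary C10 and a doubly ortho-substituted arene, and all acetals remain.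

Step 9
Reactants: 18 the protected target
Product: 19 2,4,5-trihydroxy-3-[(E)-((2S,4aR,8aS)-2,5,5,8a-tetramethyloctahydronaphthalen-1(2H)-ylidene)methyl]benzaldehyde (CNP0111013.2)
Conditions: 2 M aq HCl, THF–MeOH, rt → 40 °C, argon
Reagents that add atoms: water, O
Why: Acid-catalysed hydrolysis of acetals: dilute aqueous HCl cleaves the three MOM ethers and the dioxolane in one operation, and the mild, oxygen-free conditions are chosen so that the triphenol is not oxidised and the ortho-phenols do not add across C9=C11.

Compound list
1 | 2,4,5-trihydroxybenzaldehyde | O=Cc1cc(O)c(O)cc1O | starting material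
2 | 2,4,5-tris(methoxymethoxy)benzaldehyde | O=Cc1cc(OCOC)c(OCOC)cc1OCOC | intermediate
3 | 2-[2,4,5-tris(methoxymethoxy)phenyl]-1,3-dioxolane | COCOc1cc(OCOC)c(OCOC)cc1C1OCCO1 | intermediate
4 | [3-(1,3-dioxolan-2-yl)-2,5,6-tris(methoxymethoxy)phenyl]lithium | [Li]c1c(OCOC)c(OCOC)cc(C2OCCO2)c1OCOC | intermediate
5 | 3-(1,3-dioxolan-2-yl)-2,5,6-tris(methoxymethoxy)benzaldehyde | O=Cc1c(OCOC)c(OCOC)cc(C2OCCO2)c1OCOC | intermediate
6 | (S)-pulegone | C[C@H]1CCC(=C(C)C)C(=O)C1 | starting material
7 | (E)-1,3-bis(trimethylsilyl)propene | C[Si](C)(C)C/C=C/[Si](C)(C)C | starting material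
8 | trichlorotitanium enolate of the conjugate adduct (C5=C10, Cl3Ti–O on C10; C3 epimers) | C[C@H]1CCC(=C(O[Ti](Cl)(Cl)Cl)C1)C(C)(C)C(C=C)[Si](C)(C)C | intermediate
9 | (5S)-5-methyl-2-[2-methyl-3-(trimethylsilyl)pent-4-en-2-yl]cyclohexan-1-one, mixture of epimers at ring C2 (drimane C5) and at C3 | C[C@H]1CCC(C(C)(C)C(C=C)[Si](C)(C)C)C(=O)C1 | intermediate
10 | (2R,5S)-5-methyl-2-[2-methyl-3-(trimethylsilyl)pent-4-en-2-yl]cyclohexan-1-one (side chain trans to the ring methyl; C3 epimers) | C[C@H]1CC[C@H](C(C)(C)C(C=C)[Si](C)(C)C)C(=O)C1 | intermediate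
11 | lithium enolate of 10 towards C9 (C9=C10–OLi) | C[C@H]1CC[C@H](C(C)(C)C(C=C)[Si](C)(C)C)C(O[Li])=C1 | intermediate
12 | lithium aldolate from 11 and 5 (C9–C11 bond, OLi on C11; diastereomer mixture at C9 and C11) | C[C@H]1CC[C@H](C(C)(C)C(C=C)[Si](C)(C)C)C(=O)C1C(O[Li])c1c(OCOC)c(OCOC)cc(C2OCCO2)c1OCOC | intermediate
13 | C11 methanesulfonate of the aldol adduct (diastereomer mixture at C9 and C11) | C[C@H]1CC[C@H](C(C)(C)C(C=C)[Si](C)(C)C)C(=O)C1C(OS(C)(=O)=O)c1c(OCOC)c(OCOC)cc(C2OCCO2)c1OCOC | intermediate
14 | (2E,3S,6R)-2-{[3-(1,3-dioxolan-2-yl)-2,5,6-tris(methoxymethoxy)phenyl]methylidene}-3-methyl-6-[2-methyl-3-(trimethylsilyl)pent-4-en-2-yl]cyclohexan-1-one (C3 epimers) | C[C@H]1CC[C@H](C(C)(C)C(C=C)[Si](C)(C)C)C(=O)/C1=C/c1c(OCOC)c(OCOC)cc(C2OCCO2)c1OCOC | intermediate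
15 | (2E,3S,6R)-2-{[3-(1,3-dioxolan-2-yl)-2,5,6-tris(methoxymethoxy)phenyl]methylidene}-1,3-dimethyl-6-[2-methyl-3-(trimethylsilyl)pent-4-en-2-yl]cyclohexan-1-ol (key-step precursor; epimers at the carbinol carbon and at C3) | C[C@H]1CC[C@H](C(C)(C)C(C=C)[Si](C)(C)C)C(C)(O)/C1=C/c1c(OCOC)c(OCOC)cc(C2OCCO2)c1OCOC | intermediate
16 | allyl cation C10–C9–C11 formed from 15 by loss of hydroxide (C3 epimers) | C[C@H]1CC[C@H](C(C)(C)C(C=C)[Si](C)(C)C)[C+](C)/C1=C/c1c(OCOC)c(OCOC)cc(C2OCCO2)c1OCOC | intermediate
17 | 2-{3-[(E)-((2S,4aR,8aS)-2,5,5,8a-tetramethyl-3,4,4a,5,8,8a-hexahydronaphthalen-1(2H)-ylidene)methyl]-2,4,5-tris(methoxymethoxy)phenyl}-1,3-dioxolane (cis-fused, H5 and both ring methyls on one face; C2=C3 alkene) | C[C@H]1CC[C@@H]2C(C)(C)C=CC[C@]2(C)/C1=C/c1c(OCOC)c(OCOC)cc(C2OCCO2)c1OCOC | intermediate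
18 | 2-{3-[(E)-((2S,4aR,8aS)-2,5,5,8a-tetramethyloctahydronaphthalen-1(2H)-ylidene)methyl]-2,4,5-tris(methoxymethoxy)phenyl}-1,3-dioxolane | C[C@H]1CC[C@@H]2C(C)(C)CCC[C@]2(C)/C1=C/c1c(OCOC)c(OCOC)cc(C2OCCO2)c1OCOC | intermediate
19 | 2,4,5-trihydroxy-3-[(E)-((2S,4aR,8aS)-2,5,5,8a-tetramethyloctahydronaphthalen-1(2H)-ylidene)methyl]benzaldehyde | C[C@H]1CC[C@@H]2C(C)(C)CCC[C@]2(C)/C1=C/c1c(O)c(O)cc(C=O)c1O | target

Total step count: 9.
Longest linear sequence: 8 steps (steps 1, 2, 3, 5, 6, 7, 8, 9 from 1); 6 steps from 6.

Steps most likely to fail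

1. Step 7. What may go wrong: after ionisation the cation may lose a proton (from the C10 methyl or from C5), or the allylsilane may be protodesilylated, before the C1–C10 bond forms. Attack may also be unselective between the two faces of C10, and the Lewis acid may cleave the MOM ethers or the dioxolane. Fallback (conjugate addition in place of cation capture, same bond formed): setting out from 15, oxidative 1,3-transposition of the tertiary allylic alcohol (Babler–Dauben oxidation; [C5H5NH][CrO3Cl], NaOAc, 4 Å MS, CH2Cl2) should give the transposed aryl enone F1, with C10=C9 inside ring B and a ketone at C11. Fluoride-triggered intramolecular Sakurai conjugate addition of the allylsilane to C10 (TBAF, DMF, 4 Å MS) should then close ring A to the cis-fused aryl ketone F2, the side chain again being held pseudoaxial by the C10 methyl. LiAlH4 in THF reduces the C11 ketone to the benzylic alcohol F3. Dehydration with the Burgess reagent (toluene, 50 °C), possible only towards C9, should favour the E alkene and comes back to the route at 17.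

2. Step 4. What may go wrong: the silyl-bearing carbon of 7 may be too hindered to attack the β,β-disubstituted enone, so that protodesilylation of 7 or decomposition of 6 by TiCl4 takes over. Fallback (sigmatropic route to the same ketone): setting out from 6, 1,2-addition of [1-(trimethylsilyl)allyl]lithium (from allyltrimethylsilane, s-BuLi, TMEDA, THF, −78 °C), which reacts through the carbon remote from silicon, should give the tertiary dienol F4. Anionic oxy-Cope rearrangement (KH, 18-crown-6, THF, rt → 50 °C) joins C4 to the silyl-bearing carbon and delivers the potassium enolate F5. Its protonation gives mixture 9, and the NaOMe equilibration of step 4 comes back to the route at 10.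

3. Step 5. What may go wrong: slow addition between the hindered enolate and the doubly ortho-substituted aldehyde, retro-aldol cleavage before mesylation, or base-induced epimerisation of C5 in the arylidene ketone. Fallback (the C11–aryl bond is made instead of the C9–C11 bond): setting out from 10, condensation with t-BuOCH(NMe2)2 (toluene, 90 °C) at the C9 methylene should give the enaminone F6. Aryllithium 4, made from 3 as in step 3, is transmetalated with MgBr2·OEt2 to the arylmagnesium bromide F7. This adds to the β-carbon of F6 and loses dimethylamine on mild acidic work-up (addition–elimination on a vinylogous amide), which comes back to the route at 14 and makes aldehyde 5 unnecessary.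

Further compounds
F1 | step 7 | transposed aryl enone (C10=C9 in ring B, C11 ketone; C3 epimers) | C[C@H]1CC[C@H](C(C)(C)C(C=C)[Si](C)(C)C)C(C)=C1C(=O)c1c(OCOC)c(OCOC)cc(C2OCCO2)c1OCOC
F2 | step 7 | cis-fused aryl ketone (ring A closed, C2=C3 alkene, C9–H epimers) | C[C@H]1CC[C@@H]2C(C)(C)C=CC[C@]2(C)C1C(=O)c1c(OCOC)c(OCOC)cc(C2OCCO2)c1OCOC
F3 | step 7 | benzylic C11 alcohol from F2 (diastereomer mixture at C9 and C11) | C[C@H]1CC[C@@H]2C(C)(C)C=CC[C@]2(C)C1C(O)c1c(OCOC)c(OCOC)cc(C2OCCO2)c1OCOC
F4 | step 4 | tertiary dienol, (5S)-5-methyl-2-(propan-2-ylidene)-1-[(E)-3-(trimethylsilyl)prop-2-en-1-yl]cyclohexan-1-ol (carbinol epimers) | C[C@H]1CCC(=C(C)C)C(O)(C/C=C/[Si](C)(C)C)C1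
F5 | step 4 | potassium enolate of 9 (C5=C10–OK; C3 epimers) | C[C@H]1CCC(=C(O[K])C1)C(C)(C)C(C=C)[Si](C)(C)C
F6 | step 5 | enaminone, (2E,3S,6R)-2-[(dimethylamino)methylidene]-3-methyl-6-[2-methyl-3-(trimethylsilyl)pent-4-en-2-yl]cyclohexan-1-one (C3 epimers) | C[C@H]1CC[C@H](C(C)(C)C(C=C)[Si](C)(C)C)C(=O)/C1=C/N(C)C
F7 | step 5 | [3-(1,3-dioxolan-2-yl)-2,5,6-tris(methoxymethoxy)phenyl]magnesium bromide | Br[Mg]c1c(OCOC)c(OCOC)cc(C2OCCO2)c1OCOC
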